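Readings and results are calculated for an exercise, and the scatter is random.

Of each hand's charge the readings showed what fraction was left, and both hands meet the same coupling partner, so I counted the lifetimes each hand had gone through, as minus the logarithm of that fraction.

| flask | left-handed substrate | right-handed substrate | protic impurity | solid reagent | remark | time |
|---|---|---|---|---|---|---|
| amber | 10 mM | 10 mM | 6 mM | 1.5 equiv | run made earlier |  |
| violet | 40 mM | 40 mM | 6 mM | 1.5 equiv | run made earlier |  |
| red | 20 mM | 20 mM | 6 mM | 3 equiv | run made earlier |  |
| flask | 20 mM | 20 mM | 6.00 mM | 1.50 equiv |  | 4.0 min |

| run | time / min | left-handed substrate / % | right-handed substrate / % |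
|---|---|---|---|
| amber | 0.417 | 49.9 | 50.0 |
| amber | 0.833 | 49.1 | 49.5 |
| amber | 2.00 | 47.1 | 49.3 |
| amber | 5.00 | 37.9 | 44.3 |
| violet | 0.667 | 49.7 | 50.3 |
| violet | 1.50 | 49.2 | 49.4 |
| violet | 3.00 | 45.6 | 48.5 |
| violet | 5.00 | 41.7 | 46.3 |
| red | 0.667 | 49.0 | 50.1 |
| red | 1.50 | 48.8 | 49.5 |
| red | 3.00 | 45.4 | 47.9 |
| red | 5.00 | 38.2 | 45.0 |

(each reading ± 0.3 percentage points)

- coupling partner is single-handed; left-handed substrate and right-handed substrate are mirror images of each other, charged as a racemate, each of them at the stated concentration
- given per volume of solution although it is solid: solid reagent
- steps under discussion: solid reagent <-> coupling partner; coupling partner <-> dormant form; coupling partner + protic impurity -> quenched reagent; coupling partner + right-handed substrate -> right-handed product; coupling partner + left-handed substrate -> left-handed product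
- at the start none of the solid reagent is in solution
- an excess is the difference of the two amounts in percent of their sum
- an excess is below zero if the other one leads
- the handed part of coupling partner does not stay in what it makes, so the products of the two hands are mirror images too

1. part of the left-handed substrate and right-handed substrate charged together that has reacted at 4.0 min
2. excess of left-handed product over right-handed product in the product at 4.0 min
3. excess of right-handed substrate over left-handed substrate among what is left of the two at 4.0 min

The ratio of the two counts needs no knowledge of how fast coupling partner appears, so I took it at the last reading of the three runs and averaged: 2.40, the selectivity factor, lifetimes of the left-handed substrate per lifetime of the right-handed one. The flask's substrate charge lies between amber's and violet's, with the same protic impurity and the same equivalents of solid reagent, so I read the left-handed count at 4.0 min on straight lines between their readings and averaged, which gave 0.171. Dividing by the factor gave the right-handed count, and the two counts gave me 11.3% reacted, a product excess of 39.2% and a substrate excess of 4.98%. The forecast, on the ground that “The flask sits between amber and violet”, gave 10%, 39% and 4.3%, lower than mine on the first and third. The flask gave 11.3%, 41.3% and 5.24%.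

    solid reagent ⇌ coupling partner, rate k1*(cs1 - [coupling partner]) while solid is left; crystals form when [coupling partner] > cs1 (solubility = 13.0 mM, k = 0.00580 s⁻¹)
    coupling partner ⇌ dormant form (K = 2.80, k = 0.00340 s⁻¹)
    coupling partner + protic impurity → quenched reagent (k = 12.0 M⁻¹ s⁻¹)
    coupling partner + right-handed substrate → right-handed product (k = 0.150 M⁻¹ s⁻¹)
    coupling partner + left-handed substrate → left-handed product (k = 0.380 M⁻¹ s⁻¹)

These three results give back a factor of 2.53 and a left-handed count of 0.173, and at 4.00 min, with 0.42% of the protic impurity left in the flask, that impurity used coupling partner at 0.047 of the rate of the left-handed substrate, far less than the substrate took. The neighbour charged with 15 mM of protic impurity still held 12% of it at that time and reached a smaller count of 0.0668, while its 4.53% reacted and 42.6% product excess give a factor of 2.53.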